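(The readings are simulated on assumed constants; the scatter is artificial.)

Time is what I reckon in: I ask how long target has stood in a flask when the flask is stopped. These are the flasks, the questions and the earlier runs.

the same everywhere: free catalyst 0.2 mol%; second catalyst 15 mol%
- cedar: starting material 0.20 M; partner 0.90 equiv; run made earlier
- oak: starting material 0.13 M; partner 0.90 equiv; run made earlier
- alder: starting material 0.30 M; partner 0.90 equiv; run made earlier
- east: starting material 0.20 M; partner 0.900 equiv (in portions, 3, over 80 min); first portion at the start, last at 80 min; time 1.5 h
- south-west: starting material 0.20 M; partner 0.900 equiv (fed, over 80 min); all else is in the flask from the start; the feed brings no volume worth counting; time 1.5 h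
- north-east: starting material 0.20 M; partner 0.900 equiv; everything together at the start; time 1.5 h
- west: starting material 0.20 M (fed, over 80 min); partner 0.900 equiv; all else is in the flask from the start; the feed brings no volume worth counting; time 1.5 h

- the flask with the highest share of target in target plus isomer of the product ("all alike" if they lie within 1.5 percentage points) (east / south-west / north-east / west / all alike)
- share of target in target plus isomer of the product at the end, east
- share of target in target plus isomer of the product at the end, south-west
- share of target in target plus isomer of the product at the end, north-east
- share of target in target plus isomer of the product at the end, west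

- what may be going on: partner + catalyst intermediate -> second catalyst + target; starting material + free catalyst <-> free catalyst + open intermediate; target <-> isomer of the product; second catalyst + open intermediate <-> catalyst intermediate

| run | time / min | target / % | isomer of the product / % |
|---|---|---|---|
| cedar | 12.0 | 1 | 1 |
| cedar | 30.0 | 14 | 2 |
| cedar | 60.0 | 29 | 14 |
| cedar | 90.0 | 29 | 31 |
| oak | 4.00 | 0 | 0 |
| oak | 10.0 | 4 | 0 |
| oak | 25.0 | 8 | 0 |
| oak | 50.0 | 12 | 7 |
| alder | 6.00 | 1 | 0 |
| alder | 20.0 | 13 | 3 |
| alder | 40.0 | 32 | 12 |
| alder | 50.0 | 37 | 14 |

(standard deviation of a reading: 2 percentage points)

I read the cedar table downward, with every amount as a fraction of the starting material charged. At 30.0 min there is 14% target and 2% isomer of the product, so the product is still young. Between the last two rows target reads 29% both times, while isomer of the product climbs from 14% to 31%.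

Target divided by that gain per minute gives my quantity, the isomerisation clock, the time in which target standing in the cedar flask would be turned over at the present pace, a reading of 51.2 min. The alder rows at 20.0 min and 40.0 min read 50.0 min, at another concentration, though a scatter of 2 percentage points weighs heavily on so small a gain.

I define product age as the clock times ln(total product over target). The last cedar row then gives 37.2 min. North-east repeats the cedar recipe, so I expect cedar's share, 48.3%. In west, half of the starting material is still outside at 40.0 min, longer than that age, so I expect younger product there and a share above north-east. Cedar, oak and alder each hold partner, the limiting reagent by charge, at 0.90 equiv, so I leave east and south-west open.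

The forecast says west, with 56% for east, 59% for south-west, 48% for north-east and 66% for west, on the ground that “Portions and steady feed of partner both slow formation and shift it later”.

The flasks give 50.3% for east, 50.4% for south-west, 50.2% for north-east and 63.5% for west, so west stands highest.

    partner + catalyst intermediate → second catalyst + target (k = 12.0 M⁻¹ s⁻¹)
    starting material + free catalyst ⇌ free catalyst + open intermediate (K = 4.89, k = 0.825 M⁻¹ s⁻¹)
    target ⇌ isomer of the product (K = 12.0, k = 3.23 × 10⁻⁴ s⁻¹)
    second catalyst + open intermediate ⇌ catalyst intermediate (K = 2.00 M⁻¹, k = 0.0166 M⁻¹ s⁻¹)

On the clock, west's product age is 23.3 min, while east, south-west and north-east read 35.2 min, 35.1 min and 35.3 min. The forecast's south-west share corresponds to 27.0 min, so the south-west flask's product reads older than that and stands beside north-east's. A neighbour of north-east charged with 3.60 equiv of partner goes through the same reckoning: its share of 50.2% gives an age of 35.3 min, and it ends with 20.8% of the starting material left, as north-east does with 20.8%.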